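**Plan**
Retrosynthesis: the O7 benzyl ether and one ortho methyl ether of ring A are put back. The pyran ring is then cut at C8a–O1, C4a–C4 and O1–C2, giving a ring-B aryne (C8a≡C4a) and 3-methylbut-2-enal. Last, the bond from the ketone carbon to ring A is cut to an aryl aldehyde and lithiated 1,3,5-trimethoxybenzene.
Enabling feature: the pyran ring (O1, C2, C3, C4) is fused to ring B at C8a and C4a, and C4a lies between C8a and the aroyl-bearing C5. An aryne across C8a–C4a is polarised and shielded by that C5 aroyl group, so the enal oxygen goes to C8a and its carbonyl carbon to C4a.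
Forward: ring B is armed first (Br, SiMe3 by retro-Brook shift, ortho-formylation, triflation). Ring A is joined through a carbinol and oxidised to the diaryl ketone. The pyran ring closes last by the aryne/oxa-6π cascade, and BCl3 then frees both phenols.
Stereochemistry: the target is achiral; the only stereocentres on the way (carbinol 10, benzoxete 14) are racemic and are erased.

Key step: step 7

Remark: chromene numbering (O1, C2, C3, C4, C4a, C5–C8, C8a) is used throughout; ring A is the aryl ketone ring that ends as 2-hydroxy-4,6-dimethoxyphenyl and ring B is the benzo ring of the chromene. The route starts from 4-(benzyloxy)phenol, so that the aryl–silicon bond is made before any carbonyl group is present.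

**Step 1**
Reactants: 1 4-(benzyloxy)phenol
Product: 2 4-(benzyloxy)-2-bromophenol
Conditions: NBS (1.0 equiv), i-Pr2NH (cat.), CH2Cl2, 0 °C
Reagents that add atoms: N-bromosuccinimide, O=C1CCC(=O)N1Br
Why: Amine-catalysed electrophilic bromination of a phenol goes ortho to the free hydroxyl, the stronger director, since the para position is blocked, and one equivalent of NBS should stop at the monobromide.

**Step 2**
Reactants: 2 4-(benzyloxy)-2-bromophenol
Product: 5 4-(benzyloxy)-2-(trimethylsilyl)phenol, via aryl silyl ether 3 (not isolated), via aryllithium 4 (not isolated)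
Conditions: HMDS, THF, reflux, then evaporate; n-BuLi, THF, −78 °C to rt; aq NH4Cl
Reagents that add atoms: hexamethyldisilazane, C[Si](C)(C)N[Si](C)(C)C
Why: O-silylation, bromine–lithium exchange and anionic 1,3 O-to-C silyl shift (retro-Brook rearrangement) are the standard entry to ortho-silylphenols, and exchange at −78 °C is faster than deprotonation of the benzyl ether.

**Step 3**
Reactants: 5 4-(benzyloxy)-2-(trimethylsilyl)phenol
Product: 6 5-(benzyloxy)-2-hydroxy-3-(trimethylsilyl)benzaldehyde
Conditions: MgCl2, Et3N, (CH2O)n, MeCN, reflux; cold dilute HCl work-up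
Reagents that add atoms: paraformaldehyde (as formaldehyde), C=O
Why: The magnesium-phenoxide-directed ortho-formylation (Casnati–Skattebøl reaction) takes the only free ortho position, with a second formaldehyde as hydride acceptor, and the basic medium should leave the aryl–silicon bond intact.

**Step 4**
Reactants: 6 5-(benzyloxy)-2-hydroxy-3-(trimethylsilyl)benzaldehyde
Product: 7 4-(benzyloxy)-2-formyl-6-(trimethylsilyl)phenyl trifluoromethanesulfonate
Conditions: Tf2O, pyridine, CH2Cl2, 0 °C
Reagents that add atoms: trifluoromethanesulfonic anhydride, O=S(=O)(OS(=O)(=O)C(F)(F)F)C(F)(F)F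
Why: O-sulfonylation of a salicylaldehyde-type phenol is routine, installs the leaving group of the aryne precursor, and caps the oxidisable hydroquinone-monoether phenol before the later oxidation.

**Step 5**
Reactants: 7 4-(benzyloxy)-2-formyl-6-(trimethylsilyl)phenyl trifluoromethanesulfonate, 8 1,3,5-trimethoxybenzene
Product: 10 4-(benzyloxy)-2-[hydroxy(2,4,6-trimethoxyphenyl)methyl]-6-(trimethylsilyl)phenyl trifluoromethanesulfonate (racemic), via 2,4,6-trimethoxyphenyllithium 9 (not isolated)
Conditions: 8 (slight excess over n-BuLi), n-BuLi, TMEDA, THF, 0 °C to rt; then 7, −78 °C; aq NH4Cl at −78 °C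
Reagents that add atoms: none
Why: Directed ortho-lithiation of 8 between two methoxy groups gives 9, whose 1,2-addition to the aldehyde at −78 °C should be much faster than attack at triflate sulfur or at silicon; the new carbinol centre is racemic and is removed in step 6.

**Step 6**
Reactants: 10 4-(benzyloxy)-2-[hydroxy(2,4,6-trimethoxyphenyl)methyl]-6-(trimethylsilyl)phenyl trifluoromethanesulfonate
Product: 11 4-(benzyloxy)-2-(2,4,6-trimethoxybenzoyl)-6-(trimethylsilyl)phenyl trifluoromethanesulfonate
Conditions: DMP, NaHCO3, CH2Cl2, rt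
Reagents that add atoms: none
Why: Buffered Dess–Martin oxidation of a secondary benzylic alcohol avoids acid ionisation of the electron-rich benzhydrol and does not touch the triflate, the arylsilane or the benzyl ether.

**Step 7**
Reactants: 11 4-(benzyloxy)-2-(2,4,6-trimethoxybenzoyl)-6-(trimethylsilyl)phenyl trifluoromethanesulfonate, 12 3-methylbut-2-enal
Product: 16 [7-(benzyloxy)-2,2-dimethyl-2H-chromen-5-yl](2,4,6-trimethoxyphenyl)methanone, via aryne 13 (not isolated), via benzoxete 14 (not isolated), via ortho-quinone methide 15 (not isolated)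
Conditions: CsF, 12 (10 equiv), MeCN, rt, slow addition of 11
Reagents that add atoms: none
Why: Fluoride attack on silicon with loss of triflate (1,2-elimination of the ortho-silylaryl triflate) unmasks aryne 13 across C8a–C4a; the carbonyl oxygen of 12 adds to C8a and the aryl anion at C4a closes on the activated carbonyl carbon, a stepwise formal (2+2) that gives benzoxete 14. Conrotatory 4π ring opening of 14 gives ortho-quinone methide 15 with the 2-methylpropenyl arm on the oxygen side, away from the C5 aroyl group. The six-membered pyran ring then closes by thermal disrotatory oxa-6π electrocyclisation, which forms O1–C2 and restores the aromaticity of ring B. The closest known reaction type is the annulation of silylaryl-triflate-derived arynes with α,β-unsaturated aldehydes to 2H-chromenes, a relative of aryne insertion into formamide C=O bonds. No stereocentre remains, since C2 carries two methyl groups and the racemic centre of 14 is lost on ring opening. The selectivity needed is regiochemical (oxygen to C8a, carbon to C4a) and is secured by the twisted, inductively withdrawing aroyl group on C5, which shields C4a and stabilises the negative charge developing there, while excess 12 and slow addition of 11 keep 15 from being captured by a second aryne.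

**Step 8**
Reactants: 16 [7-(benzyloxy)-2,2-dimethyl-2H-chromen-5-yl](2,4,6-trimethoxyphenyl)methanone
Product: 17 (2-hydroxy-4,6-dimethoxyphenyl)(7-hydroxy-2,2-dimethyl-2H-chromen-5-yl)methanone
Conditions: BCl3, C6HMe5, CH2Cl2, −78 to 0 °C; MeOH, aq NaHCO3
Reagents that add atoms: none
Why: BCl3 with pentamethylbenzene as cation scavenger cleaves aryl benzyl ethers at low temperature, and BCl3 chelated between the ketone oxygen and an ortho methoxy group removes just one of the two equivalent ortho methyl ethers of ring A, because the boron chelate then blocks the second, while the para methoxy group is not activated.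

**Compound list**
1 | 4-(benzyloxy)phenol | Oc1ccc(OCc2ccccc2)cc1 | starting material
2 | 4-(benzyloxy)-2-bromophenol | Oc1ccc(OCc2ccccc2)cc1Br | intermediate
3 | [4-(benzyloxy)-2-bromophenoxy]trimethylsilane (aryl silyl ether, not isolated) | C[Si](C)(C)Oc1ccc(OCc2ccccc2)cc1Br | intermediate
4 | [5-(benzyloxy)-2-(trimethylsilyloxy)phenyl]lithium (aryllithium, not isolated) | [Li]c1cc(OCc2ccccc2)ccc1O[Si](C)(C)C | intermediate
5 | 4-(benzyloxy)-2-(trimethylsilyl)phenol | Oc1ccc(OCc2ccccc2)cc1[Si](C)(C)C | intermediate
6 | 5-(benzyloxy)-2-hydroxy-3-(trimethylsilyl)benzaldehyde | O=Cc1cc(OCc2ccccc2)cc([Si](C)(C)C)c1O | intermediate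
7 | 4-(benzyloxy)-2-formyl-6-(trimethylsilyl)phenyl trifluoromethanesulfonate | O=Cc1cc(OCc2ccccc2)cc([Si](C)(C)C)c1OS(=O)(=O)C(F)(F)F | intermediate
8 | 1,3,5-trimethoxybenzene | COc1cc(OC)cc(OC)c1 | starting material
9 | 2,4,6-trimethoxyphenyllithium (not isolated) | [Li]c1c(OC)cc(OC)cc1OC | intermediate
10 | 4-(benzyloxy)-2-[hydroxy(2,4,6-trimethoxyphenyl)methyl]-6-(trimethylsilyl)phenyl trifluoromethanesulfonate (racemic) | COc1cc(OC)c(C(O)c2cc(OCc3ccccc3)cc([Si](C)(C)C)c2OS(=O)(=O)C(F)(F)F)c(OC)c1 | intermediate
11 | 4-(benzyloxy)-2-(2,4,6-trimethoxybenzoyl)-6-(trimethylsilyl)phenyl trifluoromethanesulfonate | COc1cc(OC)c(C(=O)c2cc(OCc3ccccc3)cc([Si](C)(C)C)c2OS(=O)(=O)C(F)(F)F)c(OC)c1 | intermediate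
12 | 3-methylbut-2-enal | CC(C)=CC=O | starting material
13 | [5-(benzyloxy)-2,3-didehydrophenyl](2,4,6-trimethoxyphenyl)methanone (aryne across C8a–C4a, not isolated) | COc1cc(OC)c(C(=O)C2=CC(OCc3ccccc3)=CC#C2)c(OC)c1 | intermediate
14 | [4-(benzyloxy)-8-(2-methylprop-1-en-1-yl)-7-oxabicyclo[4.2.0]octa-1,3,5-trien-2-yl](2,4,6-trimethoxyphenyl)methanone (benzoxete, racemic, not isolated) | COc1cc(OC)c(C(=O)c2cc(OCc3ccccc3)cc3OC(C=C(C)C)c23)c(OC)c1 | intermediate
15 | (6Z)-3-(benzyloxy)-6-(3-methylbut-2-en-1-ylidene)-5-(2,4,6-trimethoxybenzoyl)cyclohexa-2,4-dien-1-one (ortho-quinone methide, not isolated) | CC(C)=C/C=C1\C(=O)C=C(OCc2ccccc2)C=C1C(=O)c1c(OC)cc(OC)cc1OC | intermediate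
16 | [7-(benzyloxy)-2,2-dimethyl-2H-chromen-5-yl](2,4,6-trimethoxyphenyl)methanone | COc1cc(OC)c(C(=O)c2cc(OCc3ccccc3)cc3c2C=CC(C)(C)O3)c(OC)c1 | intermediate
17 | (2-hydroxy-4,6-dimethoxyphenyl)(7-hydroxy-2,2-dimethyl-2H-chromen-5-yl)methanone | COc1cc(O)c(C(=O)c2cc(O)cc3c2C=CC(C)(C)O3)c(OC)c1 | target

**Step count**
Total: 8 steps. Longest linear sequence: 8 steps, from 1 to 17.

**Steps most likely to fail**

Step 7. The enal may lose the race for aryne 13 in three ways: fluoride may deprotonate 12 at its γ-methyl groups so that it self-condenses, the aryne may take an ene path with the methyl hydrogens of 12, or a ring-A methoxy oxygen may close onto C4a. The fallback sets out from 11 and uses the solvent as the carbonyl partner. CsF in DMF should insert 13 into the formamide C=O bond with the same regiochemical sense, and aqueous work-up should give 4-(benzyloxy)-2-hydroxy-6-(2,4,6-trimethoxybenzoyl)benzaldehyde F1. A Petasis-type condensation of F1 with 2-methylprop-1-enylboronic acid and dibenzylamine (dioxane/H2O, 90 °C) should pass through [5-(benzyloxy)-2-[1-(dibenzylamino)-3-methylbut-2-en-1-yl]-3-hydroxyphenyl](2,4,6-trimethoxyphenyl)methanone F2. F2 loses dibenzylamine to the same ortho-quinone methide 15, which closes to 16, where the route is rejoined.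

Step 8. BCl3 may ionise the tertiary allylic O1–C2 bond of the chromene, HCl may add across C3=C4, or the benzyl cation may alkylate the electron-rich rings. The fallback moves the Lewis-acid cleavages ahead of the annulation and sets out from 11. BCl3 with C6HMe5 (CH2Cl2, −78 to 0 °C) should give 4-hydroxy-2-(2-hydroxy-4,6-dimethoxybenzoyl)-6-(trimethylsilyl)phenyl trifluoromethanesulfonate F3. MOMCl with i-Pr2NEt should give 4-(methoxymethoxy)-2-[2-(methoxymethoxy)-4,6-dimethoxybenzoyl]-6-(trimethylsilyl)phenyl trifluoromethanesulfonate F4. The fluoride-triggered cascade with 12, run as in step 7, should give [7-(methoxymethoxy)-2,2-dimethyl-2H-chromen-5-yl][2-(methoxymethoxy)-4,6-dimethoxyphenyl]methanone F5. Dilute HCl in MeOH at rt then cleaves both acetals under mild protic conditions and the route is rejoined at 17.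

Step 5. The aryllithium may attack the triflate sulfur, or the lithium alkoxide formed next to the triflate may take over the triflyl group, so that the leaving group is lost before the ketone exists. The fallback builds the ketone before the triflate and sets out from 6. Two equivalents of 9 (the first is consumed by the phenol) should give 4-(benzyloxy)-2-[hydroxy(2,4,6-trimethoxyphenyl)methyl]-6-(trimethylsilyl)phenol F6. MnO2 in CH2Cl2 should oxidise only the benzylic alcohol to [5-(benzyloxy)-2-hydroxy-3-(trimethylsilyl)phenyl](2,4,6-trimethoxyphenyl)methanone F7. Triflation of F7 (Tf2O, pyridine, CH2Cl2) rejoins the route at 11.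

**Further compounds**
F1 | step 7 | 4-(benzyloxy)-2-hydroxy-6-(2,4,6-trimethoxybenzoyl)benzaldehyde | COc1cc(OC)c(C(=O)c2cc(OCc3ccccc3)cc(O)c2C=O)c(OC)c1
F2 | step 7 | [5-(benzyloxy)-2-[1-(dibenzylamino)-3-methylbut-2-en-1-yl]-3-hydroxyphenyl](2,4,6-trimethoxyphenyl)methanone | COc1cc(OC)c(C(=O)c2cc(OCc3ccccc3)cc(O)c2C(C=C(C)C)N(Cc4ccccc4)Cc5ccccc5)c(OC)c1
F3 | step 8 | 4-hydroxy-2-(2-hydroxy-4,6-dimethoxybenzoyl)-6-(trimethylsilyl)phenyl trifluoromethanesulfonate | COc1cc(O)c(C(=O)c2cc(O)cc([Si](C)(C)C)c2OS(=O)(=O)C(F)(F)F)c(OC)c1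
F4 | step 8 | 4-(methoxymethoxy)-2-[2-(methoxymethoxy)-4,6-dimethoxybenzoyl]-6-(trimethylsilyl)phenyl trifluoromethanesulfonate | COCOc1cc(OC)cc(OC)c1C(=O)c1cc(OCOC)cc([Si](C)(C)C)c1OS(=O)(=O)C(F)(F)F
F5 | step 8 | [7-(methoxymethoxy)-2,2-dimethyl-2H-chromen-5-yl][2-(methoxymethoxy)-4,6-dimethoxyphenyl]methanone | COCOc1cc(OC)cc(OC)c1C(=O)c1cc(OCOC)cc2c1C=CC(C)(C)O2
F6 | step 5 | 4-(benzyloxy)-2-[hydroxy(2,4,6-trimethoxyphenyl)methyl]-6-(trimethylsilyl)phenol | COc1cc(OC)c(C(O)c2cc(OCc3ccccc3)cc([Si](C)(C)C)c2O)c(OC)c1
F7 | step 5 | [5-(benzyloxy)-2-hydroxy-3-(trimethylsilyl)phenyl](2,4,6-trimethoxyphenyl)methanone | COc1cc(OC)c(C(=O)c2cc(OCc3ccccc3)cc([Si](C)(C)C)c2O)c(OC)c1
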